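The rate constants are those of an exercise; the rest is arithmetic.

Target is a way station in this scheme, since it goes on to over-reaction product, so a share of target asks first how long target has been kept.

in all of them: substrate 1.8 M; time 30 h
- south: temperature 25 °C
- south-east: at 5 °C until 15 h, from then on at 45 °C
- south-west: temperature 5 °C
- east: temperature 45 °C

    substrate ⇌ intermediate A (K1 = 1.7, k1 = 4.1 × 10⁻⁴ s⁻¹, Ea1 = 87.0 kJ mol⁻¹, ΔH1 = −57.0 kJ mol⁻¹)
    substrate ⇌ intermediate C (K2 = 0.62, k2 = 2.1 × 10⁻⁵ s⁻¹, Ea2 = 99.0 kJ mol⁻¹, ΔH2 = −47.0 kJ mol⁻¹)
    intermediate D → target (k3 = 2.6 × 10⁻⁵ s⁻¹, Ea3 = 102 kJ mol⁻¹)
    substrate ⇌ intermediate B (K4 = 0.26, k4 = 5.7 × 10⁻⁵ s⁻¹, Ea4 = 105 kJ mol⁻¹, ΔH4 = −90.0 kJ mol⁻¹)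
    target → over-reaction product (k5 = 6.2 × 10⁻⁶ s⁻¹, Ea5 = 95.0 kJ mol⁻¹)
    intermediate C → side product (k6 = 1.7 × 10⁻⁵ s⁻¹, Ea6 = 105 kJ mol⁻¹)
    intermediate C ⇌ intermediate D (K7 = 1.4, k7 = 5.6 × 10⁻⁴ s⁻¹, Ea7 = 81.0 kJ mol⁻¹, ΔH7 = −34.0 kJ mol⁻¹)
    (constants at 25 °C)

* the flask that comes out highest in share of target in all that became target or side product or over-reaction product, or "all alike" when all lie within 1.5 percentage points (south / south-east / south-west / east / all alike)
* share of target in all that became target or side product or over-reaction product, south
* share of target in all that became target or side product or over-reaction product, south-east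
* share of target in all that became target or side product or over-reaction product, south-west
* share of target in all that became target or side product or over-reaction product, east

- the list of constants is for 25 °C, to be carried to other temperatures by the activation energies and enthalpies

I turn the loss of target into a clock. Carried by its activation energy, target's lifetime is 705 h at 5 °C, 44.8 h at 25 °C and 4.03 h at 45 °C. My carried quantity is the exposure, the run time divided by target's lifetime: 0.670 in south, 0.0426 in south-west and 7.45 in east. If target is fed steadily, the part of it surviving is one minus exp(−exposure), over the exposure, which gives 0.729 in south.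

Next comes the fork, the selectivity between target and side product. With intermediates C and D at their equilibrium ratio, 1.4 in south, the part of the leak going to target is 0.682 there, so south gives 49.7 %. In east the ratio falls to 0.591 and the fork to 0.456.

In south-west the ratio is 3.75, but intermediates C and D relax in 4.10 h, so intermediate D trails. Under steady feed its summed amount runs short by two relaxation times of the run, and the mean ratio of D to C becomes 1.34. South-west then gives 69.2 %, and I drop its exposure of 0.0426 as smaller than my other doubts.

The weak link is the steady feed. In east it would give 6.12 %, but the pool of substrate and intermediates shrinks during the run. In east, intermediate C returns to substrate at 0.00137 s⁻¹ and drains to side product and, through intermediate D, to target at 4.48 × 10⁻⁴ s⁻¹, a third of that return, so I do not put it at its equilibrium with substrate, 0.188, but at the steady ratio 0.142. With substrate and intermediates A and B in balance, the pool in east has a lifetime of 7.22 h, which is shorter than the run of 30 h. So I reforge it with a feed that falls exponentially. Target then follows the pool down at 1.26 of the pool's remainder, times the fork, and east gives 0.883 %. In south-east the forward lifetime of substrate to intermediate C at 5 °C is 234 h, which is longer than the cold stretch of 15 h, so I count the hot remainder and get 6.65 %. My choice is south-west.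

The forecast also names south-west, with 46.5 % for south, 6.6 % for south-east, 73.5 % for south-west and 0.9 % for east. Its values for south and south-west differ from mine, and of the stepped flask it writes that “the cold phase contributes almost nothing”.

The simulation puts south-west highest at 73.5 %, with south at 49.9 %, south-east at 6.60 % and east at 0.860 %. In south at 30.0 h, target stands at 14.0 % of the charge and over-reaction product at 4.57 %, so 0.754 of the target made remains, beside the survival of 0.729 from exposure 0.670. The neighbour flask at 30 °C has exposure 1.26 and so survival 0.569, and it ends with target at 18.0 %, over-reaction product at 14.6 % and a share of 33.8 %.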